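Ring C is cut at the C4–C4a bond. O1, C2, C3 and C4 are carried as a (2R,3S)-3-aryloxy-2-methylbutanoyl chain on a ring A that already bears the (R)-configured phenylpropanoate arm at C8 and methoxy groups at the future C5 and C7; C4a is then the only free ring A carbon ortho to O1. One intramolecular Friedel–Crafts acylation joins C4 to C4a and closes ring C without touching the three stereocentres, which come from a rhodium-catalysed phenyl addition to a coumarin and from a trans-β-lactone opened with inversion. Selective C5 demethylation, O-tert-prenylation, Claisen shift to C6 and ester cleavage finish the target.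

Key step: step 7

Remark on the chemistry: the target is read as (R) at the benzylic carbon with a cis (2S,3R) pair in ring C, which maps onto the anti (2R,3R) hydroxy acid, the trans (3R,4R) lactone and, after inversion, the syn (2R,3S) aryloxy acid, so the key-step structures are kept as they stand. The O-allyl group used later is the tertiary 1,1-dimethylallyl ether, the only isomer whose Claisen shift gives a linear prenyl group. Its carbonate and the (R)-antipode of the ligand in step 1 are assumed to be purchasable; the other antipode would be used if the facial sense proves opposite.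

**Step 1**
Reactants: 1 5,7-dimethoxycoumarin; 2 phenylboronic acid
Product: 3 (4R)-5,7-dimethoxy-4-phenyl-3,4-dihydro-2H-chromen-2-one
Conditions: Rh(acac)(C2H4)2 (3 mol %), (R)-SEGPHOS (3.3 mol %), dioxane/H2O, 60 °C
Reagents that add atoms: none
Why: Hayashi–Miyaura rhodium-catalysed asymmetric 1,4-addition of the arylboronic acid to the coumarin enoate, in which the (R)-SEGPHOS-bound phenylrhodium species is expected to add to one enantioface at C4 and set the benzylic stereocentre as (R), as it does for simple coumarins, while the lactone and both methyl ethers stay inert.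

**Step 2**
Reactants: 3 (4R)-5,7-dimethoxy-4-phenyl-3,4-dihydro-2H-chromen-2-one
Product: 4 methyl (3R)-3-(2-hydroxy-4,6-dimethoxyphenyl)-3-phenylpropanoate
Conditions: NaOMe (1.1 equiv), MeOH, 0 °C; AcOH quench
Reagents that add atoms: sodium methoxide (NaOMe), [Na+].[O-]C
Why: Base-mediated transesterification of the aryl lactone, driven by release of the phenoxide as the better leaving group, should open the ring at 0 °C without touching the benzylic stereocentre, which is not alpha to the carbonyl.

**Step 3**
Reactants: 5 methyl (R)-3-hydroxybutanoate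
Product: 7 methyl (2R,3R)-3-hydroxy-2-methylbutanoate, via dilithium alkoxide enolate 6 (not isolated)
Conditions: LiN(iPr)2 (2.2 equiv), THF, −78 to −20 °C; MeI, −78 to 0 °C; AcOH quench
Reagents that add atoms: iodomethane, CI
Why: Fráter–Seebach alkylation, in which the chelated dilithium alkoxide enolate is methylated on the face opposite the C3 methyl group, so the new C2 stereocentre should form anti to the hydroxyl under substrate control.

**Step 4**
Reactants: 7 methyl (2R,3R)-3-hydroxy-2-methylbutanoate
Product: 8 (2R,3R)-3-hydroxy-2-methylbutanoic acid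
Conditions: LiOH (2 equiv), THF/H2O, 0 °C to rt; then aq. HCl to pH 2
Reagents that add atoms: lithium hydroxide (LiOH), [Li+].[OH-]
Why: Ester saponification under mild hydroxide conditions should give the acid without retro-aldol cleavage or C2 epimerisation, because the carboxylate formed is not enolised at these temperatures.

**Step 5**
Reactants: 8 (2R,3R)-3-hydroxy-2-methylbutanoic acid
Product: 10 (3R,4R)-3,4-dimethyloxetan-2-one, via mixed benzenesulfonic anhydride 9 (not isolated)
Conditions: PhSO2Cl (2 equiv), pyridine, 0 °C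
Reagents that add atoms: none
Why: β-Lactonisation by carboxyl activation, in which the C3 hydroxyl attacks the mixed sulfonic anhydride, so the C3–O bond is never broken and the anti acid should give the trans lactone with both stereocentres retained.

**Step 6**
Reactants: 4 methyl (3R)-3-(2-hydroxy-4,6-dimethoxyphenyl)-3-phenylpropanoate; 10 (3R,4R)-3,4-dimethyloxetan-2-one
Product: 12 (2R,3S)-3-{3,5-dimethoxy-2-[(1R)-3-methoxy-3-oxo-1-phenylpropyl]phenoxy}-2-methylbutanoic acid, via sodium phenoxide 11 (not isolated)
Conditions: NaH (1.0 equiv), DMF, 0 °C; then 10 (1.2 equiv), 0 to 40 °C; aq. HCl work-up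
Reagents that add atoms: none
Why: SN2 ring opening of the strained β-lactone by alkyl–oxygen cleavage, in which the phenoxide attacks C4 of the oxetanone with inversion and turns the (4R) centre into the (3S) aryloxy centre while C2 is untouched, acyl attack should be reversible, and the carboxylate product cannot undergo β-elimination.

**Step 7**
Reactants: 12 (2R,3S)-3-{3,5-dimethoxy-2-[(1R)-3-methoxy-3-oxo-1-phenylpropyl]phenoxy}-2-methylbutanoic acid
Product: 14 methyl (3R)-3-[(2S,3R)-5,7-dimethoxy-2,3-dimethyl-4-oxo-3,4-dihydro-2H-chromen-8-yl]-3-phenylpropanoate, via acid chloride 13 (not isolated)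
Conditions: 1-chloro-N,N,2-trimethylprop-1-en-1-amine (1.2 equiv), CH2Cl2, 0 °C; then SnCl4 (1.2 equiv), CH2Cl2 (0.02 M), −78 °C; cold pH 7 buffer quench
Reagents that add atoms: none
Why: The α-chloroenamine converts the acid into acid chloride 13 without liberating acid or needing base, and SnCl4 then ionises 13 to an acylium (or its tight complex) that attacks C4a of ring A to give an arenium σ-complex, which loses a proton to re-aromatise. The closest known reaction type is the intramolecular Friedel–Crafts acylation of 3-aryloxyalkanoyl chlorides to chroman-4-ones. Ring C closes as a six-membered ring in an exo mode at the acyl carbon (6-exo-trig for the complexed chloride, 6-exo-dig for the free acylium), with the C4a–C8a π bond of the arene inside the new ring. No stereocentre is created; C2 and C3 come unchanged from the lactone-derived chain and the benzylic centre from the coumarin addition. The step needs regioselectivity, secured because the three-atom tether from O1 can reach only an ortho carbon and C8 already carries the phenylpropanoate arm, and it needs retention of the cis pair, which the absence of base, the low temperature and the speed of closure onto a ring activated by three oxygen donors should protect against ketene formation, enolisation at C3 and retro-oxa-Michael opening. High dilution should keep the remote free carbon C6 from being acylated by a second molecule, and the methyl ester is not activated under these conditions.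

**Step 8**
Reactants: 14 methyl (3R)-3-[(2S,3R)-5,7-dimethoxy-2,3-dimethyl-4-oxo-3,4-dihydro-2H-chromen-8-yl]-3-phenylpropanoate
Product: 15 methyl (3R)-3-[(2S,3R)-5-hydroxy-7-methoxy-2,3-dimethyl-4-oxo-3,4-dihydro-2H-chromen-8-yl]-3-phenylpropanoate
Conditions: BCl3 (1.5 equiv), CH2Cl2, −78 to 0 °C; water quench
Reagents that add atoms: none
Why: Chelation-controlled ether cleavage by the Lewis acid, in which BCl3 binds the C4 carbonyl and the peri C5 methoxy oxygen in a six-membered chelate and chloride removes that methyl group only, so the C7 methyl ether, the methyl ester and ring C should survive at or below 0 °C.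

**Step 9**
Reactants: 15 methyl (3R)-3-[(2S,3R)-5-hydroxy-7-methoxy-2,3-dimethyl-4-oxo-3,4-dihydro-2H-chromen-8-yl]-3-phenylpropanoate
Product: 16 methyl (3R)-3-{(2S,3R)-7-methoxy-2,3-dimethyl-5-[(2-methylbut-3-en-2-yl)oxy]-4-oxo-3,4-dihydro-2H-chromen-8-yl}-3-phenylpropanoate
Conditions: Pd(PPh3)4 (5 mol %), tert-butyl (2-methylbut-3-en-2-yl) carbonate (2 equiv), THF, 0 °C to rt
Reagents that add atoms: tert-butyl (2-methylbut-3-en-2-yl) carbonate, CC(C)(C)OC(=O)OC(C)(C)C=C
Why: Tsuji–Trost allylic etherification under neutral conditions, in which the carbonate ionises on zerovalent palladium with loss of CO2, the tert-butoxide formed deprotonates the phenol, and the phenoxide attacks the more substituted terminus of the 1,1-dimethyl-π-allyl complex to give the tertiary aryl ether without an external base that could epimerise C3.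

**Step 10**
Reactants: 16 methyl (3R)-3-{(2S,3R)-7-methoxy-2,3-dimethyl-5-[(2-methylbut-3-en-2-yl)oxy]-4-oxo-3,4-dihydro-2H-chromen-8-yl}-3-phenylpropanoate
Product: 18 methyl (3R)-3-[(2S,3R)-5-hydroxy-7-methoxy-2,3-dimethyl-6-(3-methylbut-2-en-1-yl)-4-oxo-3,4-dihydro-2H-chromen-8-yl]-3-phenylpropanoate, via ortho dienone 17 (not isolated)
Conditions: toluene, 110 °C
Reagents that add atoms: none
Why: Aromatic Claisen rearrangement, in which the [3,3] shift can only end at C6, the single free ortho carbon of the C5 oxygen, and inverts the allyl unit so that C6 carries the linear 3-methylbut-2-enyl group once the dienone tautomerises to the chelated phenol.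

**Step 11**
Reactants: 18 methyl (3R)-3-[(2S,3R)-5-hydroxy-7-methoxy-2,3-dimethyl-6-(3-methylbut-2-en-1-yl)-4-oxo-3,4-dihydro-2H-chromen-8-yl]-3-phenylpropanoate
Product: 19 (3R)-3-[(2S,3R)-5-hydroxy-7-methoxy-2,3-dimethyl-6-(3-methylbut-2-en-1-yl)-4-oxo-3,4-dihydro-2H-chromen-8-yl]-3-phenylpropanoic acid
Conditions: Me3SnOH (5 equiv), ClCH2CH2Cl, 70 °C; then dilute aq. HCl wash
Reagents that add atoms: trimethyltin hydroxide (Me3SnOH), C[Sn](C)(C)O
Why: Mild ester hydrolysis by tin-assisted acyl–oxygen cleavage should free the acid under near-neutral conditions that leave the base-sensitive cis C2/C3 pair, the prenyl alkene and the phenol untouched.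

**Compound list**

1 | 5,7-dimethoxycoumarin | COc1cc(OC)c2C=CC(=O)Oc2c1 | starting material
2 | phenylboronic acid | OB(O)c1ccccc1 | starting material
3 | (4R)-5,7-dimethoxy-4-phenyl-3,4-dihydro-2H-chromen-2-one | O=C1C[C@H](c2ccccc2)c2c(OC)cc(OC)cc2O1 | intermediate
4 | methyl (3R)-3-(2-hydroxy-4,6-dimethoxyphenyl)-3-phenylpropanoate | COC(=O)C[C@H](c1ccccc1)c1c(O)cc(OC)cc1OC | intermediate
5 | methyl (R)-3-hydroxybutanoate | C[C@@H](O)CC(=O)OC | starting material
6 | dilithium (1E,3R)-1-methoxybut-1-ene-1,3-diolate (chelated alkoxide enolate) | C[C@@H]([O-])/C=C(\[O-])OC.[Li+].[Li+] | intermediate (not isolated)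
7 | methyl (2R,3R)-3-hydroxy-2-methylbutanoate | C[C@@H](O)[C@@H](C)C(=O)OC | intermediate
8 | (2R,3R)-3-hydroxy-2-methylbutanoic acid | C[C@@H](O)[C@@H](C)C(=O)O | intermediate
9 | (2R,3R)-3-hydroxy-2-methylbutanoic benzenesulfonic anhydride | C[C@@H](O)[C@@H](C)C(=O)OS(=O)(=O)c1ccccc1 | intermediate (not isolated)
10 | (3R,4R)-3,4-dimethyloxetan-2-one | C[C@H]1OC(=O)[C@@H]1C | intermediate
11 | sodium 3,5-dimethoxy-2-[(1R)-3-methoxy-3-oxo-1-phenylpropyl]phenolate | COC(=O)C[C@H](c1ccccc1)c1c([O-])cc(OC)cc1OC.[Na+] | intermediate (not isolated)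
12 | (2R,3S)-3-{3,5-dimethoxy-2-[(1R)-3-methoxy-3-oxo-1-phenylpropyl]phenoxy}-2-methylbutanoic acid | COc1cc(OC)c([C@H](CC(=O)OC)c2ccccc2)c(O[C@@H](C)[C@@H](C)C(=O)O)c1 | intermediate (key-step precursor)
13 | (2R,3S)-3-{3,5-dimethoxy-2-[(1R)-3-methoxy-3-oxo-1-phenylpropyl]phenoxy}-2-methylbutanoyl chloride | COc1cc(OC)c([C@H](CC(=O)OC)c2ccccc2)c(O[C@@H](C)[C@@H](C)C(=O)Cl)c1 | intermediate (not isolated)
14 | methyl (3R)-3-[(2S,3R)-5,7-dimethoxy-2,3-dimethyl-4-oxo-3,4-dihydro-2H-chromen-8-yl]-3-phenylpropanoate | COc1cc(OC)c2c(c1[C@H](CC(=O)OC)c1ccccc1)O[C@@H](C)[C@@H](C)C2=O | intermediate (key-step product)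
15 | methyl (3R)-3-[(2S,3R)-5-hydroxy-7-methoxy-2,3-dimethyl-4-oxo-3,4-dihydro-2H-chromen-8-yl]-3-phenylpropanoate | COc1cc(O)c2c(c1[C@H](CC(=O)OC)c1ccccc1)O[C@@H](C)[C@@H](C)C2=O | intermediate
16 | methyl (3R)-3-{(2S,3R)-7-methoxy-2,3-dimethyl-5-[(2-methylbut-3-en-2-yl)oxy]-4-oxo-3,4-dihydro-2H-chromen-8-yl}-3-phenylpropanoate | COc1cc(OC(C)(C)C=C)c2c(c1[C@H](CC(=O)OC)c1ccccc1)O[C@@H](C)[C@@H](C)C2=O | intermediate
17 | methyl (3R)-3-[(2S,3R)-7-methoxy-2,3-dimethyl-6-(3-methylbut-2-en-1-yl)-4,5-dioxo-3,4,5,6-tetrahydro-2H-chromen-8-yl]-3-phenylpropanoate (C6 unassigned) | COC1=C([C@H](CC(=O)OC)c2ccccc2)C2=C(C(=O)[C@H](C)[C@H](C)O2)C(=O)C1CC=C(C)C | intermediate (not isolated)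
18 | methyl (3R)-3-[(2S,3R)-5-hydroxy-7-methoxy-2,3-dimethyl-6-(3-methylbut-2-en-1-yl)-4-oxo-3,4-dihydro-2H-chromen-8-yl]-3-phenylpropanoate | COc1c(CC=C(C)C)c(O)c2c(c1[C@H](CC(=O)OC)c1ccccc1)O[C@@H](C)[C@@H](C)C2=O | intermediate
19 | (3R)-3-[(2S,3R)-5-hydroxy-7-methoxy-2,3-dimethyl-6-(3-methylbut-2-en-1-yl)-4-oxo-3,4-dihydro-2H-chromen-8-yl]-3-phenylpropanoic acid | COc1c(CC=C(C)C)c(O)c2c(c1[C@H](CC(=O)O)c1ccccc1)O[C@@H](C)[C@@H](C)C2=O | target

Total step count: 11
Longest linear sequence: 9 steps (steps 3, 4, 5, 6, 7, 8, 9, 10, 11, from compound 5 to compound 19)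

**Steps most likely to fail**

Step 7 (key step). The cis relationship could be lost through enolisation at C3 or through ring opening and reclosure by a retro-oxa-Michael path while the acyl group is activated, and a second molecule could be acylated at C6. The fallback closes ring C through the O1–C2 bond instead. It sets out from 4, which is O-acylated with (E)-2-methylbut-2-enoyl chloride in pyridine/CH2Cl2 to the aryl ester 3,5-dimethoxy-2-[(1R)-3-methoxy-3-oxo-1-phenylpropyl]phenyl (E)-2-methylbut-2-enoate F1. A TiCl4-mediated Fries rearrangement moves the acyl group to the free ortho carbon and gives methyl (3R)-3-{2-hydroxy-4,6-dimethoxy-3-[(E)-2-methylbut-2-enoyl]phenyl}-3-phenylpropanoate F2. A cinchona alkaloid-catalysed intramolecular oxa-Michael addition (quinine or quinidine, whichever matches the benzylic centre, chlorobenzene, rt) with kinetic protonation at C3 should then give the cis chromanone, and the route is rejoined at 14.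

Step 6. Substitution at the hindered secondary carbon may be slow, so that acyl attack, addition of further lactone to the product carboxylate, or loss of methoxide from the phenoxide ester by relactonisation takes over. The fallback activates the alcohol instead of opening a lactone. It sets out from 8, which is alkylated at the carboxylate with benzyl bromide and KHCO3 in DMF to benzyl (2R,3R)-3-hydroxy-2-methylbutanoate F3. A Mitsunobu etherification of F3 with phenol 4 (PPh3, diisopropyl azodicarboxylate, toluene, 0 °C to rt) inverts the carbinol carbon and gives benzyl (2R,3S)-3-{3,5-dimethoxy-2-[(1R)-3-methoxy-3-oxo-1-phenylpropyl]phenoxy}-2-methylbutanoate F4. Hydrogenolysis (H2, Pd/C, EtOAc) removes the benzyl ester only, and the route is rejoined at 12.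

Step 9. The hydrogen-bonded C5 phenol may be a poor nucleophile, and palladium may re-ionise the tertiary ether so that it drifts to the linear O-prenyl isomer, which would give the wrong allyl isomer at C6 on rearrangement. The fallback forms the C6–C bond by cross-coupling. It sets out from 15, which is iodinated at its only free aromatic carbon with N-iodosuccinimide in CH2Cl2 at 0 °C to methyl (3R)-3-[(2S,3R)-5-hydroxy-6-iodo-7-methoxy-2,3-dimethyl-4-oxo-3,4-dihydro-2H-chromen-8-yl]-3-phenylpropanoate F5. A Stille coupling with tributyl(3-methylbut-2-en-1-yl)stannane (Pd2(dba)3, tri(2-furyl)phosphine, DMF, 60 °C, no base) should couple through the less hindered allyl terminus, and the route is rejoined at 18, so that step 10 is not needed.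

**Further compounds**

F1 | step 7 | 3,5-dimethoxy-2-[(1R)-3-methoxy-3-oxo-1-phenylpropyl]phenyl (E)-2-methylbut-2-enoate | COC(=O)C[C@H](c1ccccc1)c1c(OC(=O)/C(C)=C/C)cc(OC)cc1OC
F2 | step 7 | methyl (3R)-3-{2-hydroxy-4,6-dimethoxy-3-[(E)-2-methylbut-2-enoyl]phenyl}-3-phenylpropanoate | COC(=O)C[C@H](c1ccccc1)c1c(O)c(C(=O)/C(C)=C/C)c(OC)cc1OC
F3 | step 6 | benzyl (2R,3R)-3-hydroxy-2-methylbutanoate | C[C@@H](O)[C@@H](C)C(=O)OCc1ccccc1
F4 | step 6 | benzyl (2R,3S)-3-{3,5-dimethoxy-2-[(1R)-3-methoxy-3-oxo-1-phenylpropyl]phenoxy}-2-methylbutanoate | COc1cc(OC)c([C@H](CC(=O)OC)c2ccccc2)c(O[C@@H](C)[C@@H](C)C(=O)OCc2ccccc2)c1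
F5 | step 9 | methyl (3R)-3-[(2S,3R)-5-hydroxy-6-iodo-7-methoxy-2,3-dimethyl-4-oxo-3,4-dihydro-2H-chromen-8-yl]-3-phenylpropanoate | COc1c(I)c(O)c2c(c1[C@H](CC(=O)OC)c1ccccc1)O[C@@H](C)[C@@H](C)C2=O
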